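## Structural features

The target is an 8,3'-neolignan built from two C6C3 units. With the usual atom labels, ring A is the 3,4-dimethoxyphenyl ring, the chain is C7H2–C8H(C9H3), and ring B is the cross-conjugated cyclohexa-2,5-dienone C1'(allyl)=C2'H–C3'(OMe)(C8)–C4'(OMe)=C5'H–C6'(=O). The halves are joined only by the bond C8–C3'. The fully substituted, oxygen-bearing, doubly allylic carbon C3' (S) therefore stands next to the tertiary carbon C8 (S) of a freely rotating chain, and these are the only stereocentres. Ring B is a para-quinol methyl ether and is fragile in three ways: reduction or hydride attack at C6' followed by loss of methanol aromatises it, strong acid starts a dienone–phenol shift, and an oxygen placed on C7 can close a five-membered ring onto the acceptor carbons C2' or C4'. A cation at C7 would be stabilised by ring A and caught by C5' or by the oxygen on C4', and the skipped allyl group on C1' rules out hydrogenation and hydroboration. The real difficulty is the C3'/C8 pair: ring B is flat with two equally open faces, and methyl and arylmethyl on C8 differ too little in size for useful 1,2-induction in either direction, so the pair must be set as a group in a cyclic, stereospecific event. The key step exploits the allyl unit C1'=C2'–C3' of ring B together with the methoxy group on C3'. Moving the double bond to C2'=C3' and placing an acyloxy group on C1' turns ring B into an ortho-quinol ester, a cyclic allylic ester whose far terminus C3' is an enol ether carbon, which is the retron of an ester enolate Claisen rearrangement. Stripped of its allyl group and ester, that ortho-quinol is the C2-symmetric 4,5-dimethoxy-1,2-benzoquinone, so all of ring B with its three oxygen atoms comes from one flat, achiral compound.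

## Logic of the disconnections

**15 to 11 and 12.** The bond between C7 and C1 of ring A is cut. Ring A plays no part in the stereochemical problem. Cutting here keeps C7 a primary sp3 carbon that never carries a cation or, next to ring A, an alkoxide. The gain is that ring A becomes the commodity halide 12 and that C7 can be traced back to a carboxyl carbon. The forward step must be an sp3–sp2 coupling mild enough for the dienone, the enol ether and the allyl group of 11. This calls for an arylzinc reagent (14, from 12 through 13) and a low temperature.

**11 to 10 to 8.** No carbon–carbon bond is cut. The carbon–iodine bond at C7 goes back to C7–OH and this to the carboxyl group of 8. The reason is that a carboxyl group on C8 is what an ester enolate rearrangement leaves behind. The gain is a crystallisable acid as the first product after the key step. The forward steps need a hydride source that prefers an activated acyl group (9) to the dienone. They also need short, non-basic handling of 10, whose hydroxyl group can reach C2' and C4'.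

**8 to 5 (key disconnection).** The bond C3'–C8 is cut, the bond C1'–O is re-formed, the double bond returns from C1'=C2' to C2'=C3', and C7 becomes an ester carbonyl carbon. This is the only cut that removes both stereocentres at once and replaces them by one auxiliary centre at C1', which vanishes in the forward step. The gain is large: 8 has a quaternary carbinol ether carbon next to a tertiary centre, whereas 5 has one stereocentre and a three-carbon acyl group. The forward step needs selective enolisation of the ester, a defined ketene acetal geometry (6), a well-ordered transition state, and a rearrangement faster than the shifts open to the allyl group on C1'. In one sentence, the route is the ester enolate Claisen rearrangement of 5.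

**5 to 4.** The acyl–oxygen bond at the oxygen on C1' is cut. This separates the three carbons C7–C9 from ring B and leaves a tertiary alcohol. The forward step must acylate a hindered, hydrogen-bonded tertiary alcohol without making its alkoxide.

**4 to 2.** The bond between C1' and the allyl CH2 is cut. This removes the last stereocentre and gives 2, whose two carbonyl groups are homotopic. Regiochemistry does not arise, and only one face selection remains. The forward step needs a 1,2-selective, enantioselective allyl transfer that stops after one addition and delivers the product as a covalent borate (3) rather than as a metal alkoxide.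

**2 to 1.** The C–O bond at the carbon ortho to the phenol oxygen is cut. The gain is a cheap commercial phenol. The forward step needs an oxidant that delivers oxygen to the free, less hindered ortho position and not to the methoxy-bearing para position.

## Other disconnections considered

**Alternative 1:** The bond C3'–OMe is cut, which is the first idea that comes to mind. The forward key step is the oxidative dearomatisation of phenol A1 in methanol, with a hypervalent iodine oxidant or at an anode, and trapping of the phenoxenium ion at C3'.
- Methanol would attack a flat cation whose two faces are told apart only by C8, that is by methyl against arylmethyl on a freely rotating bond. No useful bias at C3' can be expected.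
- The loss would fall on the last step and on an advanced enantiopure compound.
- A1 itself needs an enantioselective 1,2-diarylpropane synthesis and a regioselective allylation, so the plan is not shorter.
- The chosen plan sets both centres together in a cyclic transition state.

**Alternative 2:** The bond C3'–C8 is cut in the polar sense. The forward key step is the 1,2-addition of the secondary organolithium A3 to the C3' carbonyl group of quinone A2 (the C6' carbonyl group is deactivated as a vinylogous ester). This gives quinol A4, which is then O-methylated.
- The plan is short, but a carbon–metal bond at C8 holds its configuration only at very low temperature.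
- A2 is a good electron acceptor, so electron transfer with loss of configuration at C8 and reduction of A2 must be expected.
- The open transition state gives no reason for one face of A2 to be preferred, so both centres would be left to chance.
- In the chosen plan the same bond is made intramolecularly and suprafacially.

**Alternative 3:** The bonds C3'–C8 and C7–O(C4') are cut, following the presumed biosynthesis. The forward key step is acid ionisation of quinone monoketal A5 and attack of C8 of (E)-methylisoeugenol A6 on the resulting cation. The C7 cation then closes onto the oxygen at C4' to give hydrobenzofuranone A7. Reductive opening of C7–O and O-methylation would follow.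
- The cation offers several electrophilic positions, among them the allyl-bearing C1'.
- The C7 cation can close on carbon to bicyclo[3.2.1]octanoid skeletons.
- Nothing in the system controls absolute configuration.
- A third stereocentre at C7 is made only to be deleted, and its deletion passes once more through the C7 cation.
- The final methylation meets an ambident vinylogous acid.
- The chosen plan avoids the C7 cation altogether and is enantioselective by design.

Key step: step 4

The enantiomer of the biphenol catalyst of step 2 is chosen to direct the allyl group to the Re face of the carbonyl carbon of 2. The sense of induction is to be established on the first run.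

## Steps

Step 1
Reactants: 1 3,4-dimethoxyphenol
Product: 2 4,5-dimethoxycyclohexa-3,5-diene-1,2-dione (4,5-dimethoxy-1,2-benzoquinone)
Conditions: IBX (1.05 equiv), DMF, 20 °C
Reagents that add atoms: 2-iodoxybenzoic acid (IBX), O=C1OI(=O)(O)c2ccccc12
Why: Oxidation of an electron-rich phenol to the ortho-quinone with IBX; the aryloxy derivative of pentavalent iodine hands its oxygen intramolecularly to the free and less hindered ortho carbon, not to the methoxy-bearing para carbon. The product is a doubly vinylogous ester and should be a stable, crystalline quinone; no stereocentre is formed.

Step 2
Reactants: 2 4,5-dimethoxy-1,2-benzoquinone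
Product: 4 (6S)-6-allyl-6-hydroxy-3,4-dimethoxycyclohexa-2,4-dien-1-one, via diisopropyl borate ester 3 (not isolated)
Conditions: CH2=CHCH2B(OiPr)2 (1.3 equiv), 3,3'-dibromo-1,1'-bi-2-naphthol (15 mol %, handedness selected for the S ketol 4), PhCF3/toluene, −35 °C; then H2O, 0 °C
Reagents that add atoms: allyldiisopropoxyborane, C=CCB(OC(C)C)OC(C)C
Why: Diol-catalysed asymmetric allylboration of a ketone; the closed six-membered Zimmerman–Traxler transition state forces 1,2-addition instead of conjugate addition, and the covalent boron–oxygen bond of 3 avoids a free alkoxide, which would speed up retro-Claisen and ketol shifts of the allyl group. The two carbonyl groups of 2 are homotopic (C2 axis in the ring plane), so only a face has to be chosen, and attack on the Re face sets S at C1'. The carbonyl group left in 3 is a vinylogous ester without an activating neighbour, so a second addition is not expected.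

Step 3
Reactants: 4 (6S)-6-allyl-6-hydroxy-3,4-dimethoxycyclohexa-2,4-dien-1-one
Product: 5 (1S)-1-allyl-3,4-dimethoxy-6-oxocyclohexa-2,4-dien-1-yl propanoate
Conditions: (EtCO)2O (1.5 equiv), Et3N, DMAP (20 mol %), CH2Cl2, 0 °C
Reagents that add atoms: propanoic anhydride, CCC(=O)OC(=O)CC
Why: DMAP-catalysed acyl transfer to a tertiary alpha-ketol, the usual way from ortho-quinols to ortho-quinol esters; only amine bases are present, so no alkoxide forms and C1' is not touched. The work is done at or below 0 °C and 5 is used at once, because 6-allylcyclohexa-2,4-dienones rearrange on heating.

Step 4
Reactants: 5 (1S)-1-allyl-3,4-dimethoxy-6-oxocyclohexa-2,4-dien-1-yl propanoate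
Product: 8 (2R)-2-[(1R)-3-allyl-1,6-dimethoxy-4-oxocyclohexa-2,5-dien-1-yl]propanoic acid, via (E)-silyl ketene acetal 6 (not isolated), via trimethylsilyl ester 7 (not isolated)
Conditions: Me3SiCl/Et3N, then LiN(iPr)2 (1.15 equiv), THF, −95 °C; −95 to 20 °C; aq citric acid
Reagents that add atoms: chlorotrimethylsilane, C[Si](C)(C)Cl (its silyl group is carried by 6 and 7 only and is lost on work-up; 8 is an isomer of 5)
Why: Kinetic deprotonation of the propionyl CH2 (the dienone of 5 has no alpha-hydrogen) in the presence of Me3SiCl gives the (E)-O-silyl ketene acetal 6, whose six atoms C8=C7(OSi)–O–C1'–C2'=C3' undergo a concerted suprafacial [3,3] shift on warming; the closest known reaction type is the Ireland–Claisen rearrangement of cyclohex-2-enyl propionates and of glycal esters, in which the new carbon–carbon bond is likewise made at the oxygen-bearing terminus of a cyclic enol ether. No ring is closed: C3'–C8 is formed, C1'–O is broken, the double bond moves from C2'=C3' to C1'=C2', and the linearly conjugated dienone becomes the cross-conjugated one with release of a silyl ester carbonyl group, which makes the step irreversible. C3' is controlled by C1', because the migrating unit can reach only the face of ring B on which the C1'–O bond stands, so S at C1' becomes the spatial arrangement of 15 at C3' (descriptor R in 8 only because C8 outranks C2' there), and the auxiliary centre C1' is erased in the same event. C8 is controlled by the ketene acetal geometry and the shape of the transition state: in the chair the (E)-isomer places C9H3, cis to the ring-bound oxygen, in the open sector between C3'–OMe and C2'–H and places H8 between C3'–OMe and C4', which gives the relative configuration of 15. The chair is expected because C4', C5' and C6' are sp2 and offer no axial hydrogen to the OSiMe3 group lying over ring B, while a boat would eclipse the C8 substituents with the three substituents of the fully substituted C3'; the minor (Z)-isomer, if it takes the boat that is common for cyclic esters, gives the same diastereomer. The rate is helped by the donor OMe on the bond-forming terminus C3' and by the acyl carbon C6' on the bond-breaking carbon C1', so the shift should be complete below 20 °C. The selectivities needed are silylation before the enolate attacks C6'=O (secured by Me3SiCl being present from the start, by −95 °C and by the vinylogous ester character of C6'=O) and rearrangement of 6 before the allyl group on C1' undergoes its own Cope or retro-Claisen shift (secured by the low temperature, since those shifts of 6-allylcyclohexa-2,4-dienones need heating).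

Step 5
Reactants: 8 (2R)-2-[(1R)-3-allyl-1,6-dimethoxy-4-oxocyclohexa-2,5-dien-1-yl]propanoic acid
Product: 10 (4R)-2-allyl-4-[(2S)-1-hydroxypropan-2-yl]-4,5-dimethoxycyclohexa-2,5-dien-1-one, via acyl imidazolide 9 (not isolated)
Conditions: 1,1'-carbonyldiimidazole, THF, 0 to 20 °C; NaBH4, THF/H2O, −10 °C, short contact; aq NH4Cl
Reagents that add atoms: 1,1'-carbonyldiimidazole, O=C(n1ccnc1)n1ccnc1 (its imidazolyl group is carried by 9 only; 10 gains nothing but hydrogen)
Why: Activation of a hindered acid as the N-acylimidazole and reduction with aqueous borohydride is a standard acid-to-alcohol sequence that avoids borane (allyl group) and aluminium hydrides (dienone). The cross-conjugated dienone, further deactivated by the methoxy donor on C4', is much less electrophilic than 9, and the buffered quench limits the time in which the C7 oxygen could add to ring B. No bond to C8 or C3' is changed.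

Step 6
Reactants: 10 (4R)-2-allyl-4-[(2S)-1-hydroxypropan-2-yl]-4,5-dimethoxycyclohexa-2,5-dien-1-one
Product: 11 (4R)-2-allyl-4-[(2R)-1-iodopropan-2-yl]-4,5-dimethoxycyclohexa-2,5-dien-1-one
Conditions: PPh3 and I2 premixed, imidazole, CH2Cl2, 0 °C
Reagents that add atoms: iodine, [I][I]
Why: Appel-type iodination through the alkoxyphosphonium salt and SN2 attack of iodide at the primary carbon C7; it is fast and nearly neutral at 0 °C. Premixing phosphine and iodine keeps free phosphine away from the enone; the stereocentres are not involved (the descriptor at C8 changes only through the priority of CH2I).

Step 7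
Reactants: 11 (4R)-2-allyl-4-[(2R)-1-iodopropan-2-yl]-4,5-dimethoxycyclohexa-2,5-dien-1-one; 12 4-bromo-1,2-dimethoxybenzene
Product: 15 (4S)-2-allyl-4-[(2S)-1-(3,4-dimethoxyphenyl)propan-2-yl]-4,5-dimethoxycyclohexa-2,5-dien-1-one, via arylmagnesium bromide 13 (not isolated), via arylzinc bromide 14 (not isolated)
Conditions: 12, Mg, THF; ZnBr2, 0 °C; then 11, Ni(acac)2 (10 mol %), 4-(trifluoromethyl)styrene (1 equiv), THF/NMP, −15 °C
Reagents that add atoms: magnesium, [Mg], and zinc dibromide, Br[Zn]Br (the metal atoms are carried by 13 and 14 only; 15 is made of atoms of 11 and 12)
Why: Negishi-type sp3–sp2 coupling of a primary alkyl iodide with an arylzinc halide under Ni(acac)2 catalysis, with an electron-poor styrene that promotes reductive elimination; the method runs at −15 °C and is compatible with ketones and esters. C7 is not stereogenic, so radical character in the activation of the carbon–iodine bond does no harm, and a C7 radical has only 4-exo or 5-endo paths toward ring B. No cation and no alkoxide is ever formed at C7, which is what ring B could not tolerate.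

## Compound list

1 | 3,4-dimethoxyphenol | COc1ccc(O)cc1OC | starting material
2 | 4,5-dimethoxy-1,2-benzoquinone | COC1=CC(=O)C(=O)C=C1OC | intermediate
3 | diisopropyl (1S)-1-allyl-3,4-dimethoxy-6-oxocyclohexa-2,4-dien-1-yl borate | C=CC[C@]1(OB(OC(C)C)OC(C)C)C=C(OC)C(OC)=CC1=O | intermediate
4 | (6S)-6-allyl-6-hydroxy-3,4-dimethoxycyclohexa-2,4-dien-1-one | C=CC[C@]1(O)C=C(OC)C(OC)=CC1=O | intermediate
5 | (1S)-1-allyl-3,4-dimethoxy-6-oxocyclohexa-2,4-dien-1-yl propanoate | C=CC[C@]1(OC(=O)CC)C=C(OC)C(OC)=CC1=O | intermediate
6 | (E)-O-trimethylsilyl ketene acetal of 5 (methyl cis to the ring-bound oxygen) | C=CC[C@]1(O/C(O[Si](C)(C)C)=C\C)C=C(OC)C(OC)=CC1=O | intermediate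
7 | trimethylsilyl ester of 8 | C=CCC1=C[C@@](OC)([C@@H](C)C(=O)O[Si](C)(C)C)C(OC)=CC1=O | intermediate
8 | (2R)-2-[(1R)-3-allyl-1,6-dimethoxy-4-oxocyclohexa-2,5-dien-1-yl]propanoic acid | C=CCC1=C[C@@](OC)([C@@H](C)C(=O)O)C(OC)=CC1=O | intermediate
9 | N-acylimidazole of 8 | C=CCC1=C[C@@](OC)([C@@H](C)C(=O)n2ccnc2)C(OC)=CC1=O | intermediate
10 | (4R)-2-allyl-4-[(2S)-1-hydroxypropan-2-yl]-4,5-dimethoxycyclohexa-2,5-dien-1-one | C=CCC1=C[C@@](OC)([C@@H](C)CO)C(OC)=CC1=O | intermediate
11 | (4R)-2-allyl-4-[(2R)-1-iodopropan-2-yl]-4,5-dimethoxycyclohexa-2,5-dien-1-one | C=CCC1=C[C@@](OC)([C@@H](C)CI)C(OC)=CC1=O | intermediate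
12 | 4-bromo-1,2-dimethoxybenzene | COc1ccc(Br)cc1OC | starting material
13 | (3,4-dimethoxyphenyl)magnesium bromide | COc1ccc([Mg]Br)cc1OC | intermediate
14 | (3,4-dimethoxyphenyl)zinc bromide | COc1ccc([Zn]Br)cc1OC | intermediate
15 | (4S)-2-allyl-4-[(2S)-1-(3,4-dimethoxyphenyl)propan-2-yl]-4,5-dimethoxycyclohexa-2,5-dien-1-one | C=CCC1=C[C@@](OC)([C@@H](C)Cc2ccc(OC)c(OC)c2)C(OC)=CC1=O | target

## Step count and least certain steps

Total step count: 7. Longest linear sequence: 7 steps (1, 2, 4, 5, 8, 10, 11, 15). Compound 12 enters in step 7.

**Step 4 (key step).** The most likely failure is consumption of the ester enolate before it is silylated.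
- The ester is an alpha-acyloxy ketone, so the enolate can close a five-membered aldol lactone onto C6'=O. It can also expel the ortho-quinolate as a leaving group with ketene formation, after which ring B aromatises.
- A second weakness is leakage between chair and boat, which would lower the selectivity at C8.

**Step 2.** The most likely failure is poor facial selectivity.
- Both flanks of the reacting carbonyl group are flat sp2 carbons, and the activated 1,2-dione may also react without the catalyst.
- A degenerate 1,2-shift of the allyl group from C1' to C6' would interconvert the enantiomers and erode the enantiomeric purity.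
- Fallback, which gives up catalyst control and resolves later: from 2, indium powder and allyl bromide in aqueous THF give the racemic ortho-quinol F1.
- Steps 3 and 4 are run unchanged and lead through the racemic propionate F2 to the racemic acid F3. F3 is a single diastereomer because the rearrangement is stereospecific.
- Crystallisation with the appropriate enantiomer of 1-phenylethylamine gives the ammonium salt F4 of the wanted enantiomer. The hand of the amine is chosen so that this salt is the less soluble one.
- Acidification comes back to the route at 8.

**Step 5.** The most likely failure is ring closure of the C7 oxygen onto C4' (with loss of methanol) or onto C2' in the basic borohydride medium.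
- Next in likelihood is hydride attack at C6' followed by aromatisation through loss of methanol.
- Fallback, which lowers the oxidation level without a hard hydride and without an alkoxide: from 8, ethanethiol, EDC hydrochloride and DMAP give the S-ethyl thioester F5.
- Fukuyama reduction (Et3SiH, Pd/C, acetone) gives the aldehyde F6.
- NaBH(OAc)3 in CH2Cl2, which is weakly acidic and selective for aldehydes, comes back to the route at 10.

**Step 7.** The most likely failure is slow activation of the beta-branched iodide.
- Nickel-catalysed conjugate addition of 14 to C2', beta-hydride elimination toward C8, or internal O-alkylation by the methoxy oxygen on C4' could then take over.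
- Fallback, which makes the C7–aryl bond without a transition metal and without an alkyl halide: from 10, Dess–Martin periodinane gives the aldehyde F6.
- Condensation with 4-methylbenzenesulfonohydrazide gives the N-tosylhydrazone F7.
- Heating with 3,4-dimethoxyphenylboronic acid and K2CO3 in dioxane brings about reductive coupling. It runs through the diazoalkane, a 1,2-shift on boron and protodeboronation, and comes back to the route at 15.

## Further compounds

F1 | step 2 | racemic 6-allyl-6-hydroxy-3,4-dimethoxycyclohexa-2,4-dien-1-one (both enantiomers) | C=CC[C@]1(O)C=C(OC)C(OC)=CC1=O.C=CC[C@@]1(O)C=C(OC)C(OC)=CC1=O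
F2 | step 2 | racemic 1-allyl-3,4-dimethoxy-6-oxocyclohexa-2,4-dien-1-yl propanoate (both enantiomers) | C=CC[C@]1(OC(=O)CC)C=C(OC)C(OC)=CC1=O.C=CC[C@@]1(OC(=O)CC)C=C(OC)C(OC)=CC1=O
F3 | step 2 | racemic acid with the relative configuration of 8 (both enantiomers) | C=CCC1=C[C@@](OC)([C@@H](C)C(=O)O)C(OC)=CC1=O.C=CCC1=C[C@](OC)([C@H](C)C(=O)O)C(OC)=CC1=O
F4 | step 2 | 1-phenylethylammonium salt of 8 (amine drawn without its configuration) | C=CCC1=C[C@@](OC)([C@@H](C)C(=O)[O-])C(OC)=CC1=O.CC([NH3+])c1ccccc1
F5 | step 5 | S-ethyl thioester of 8 | C=CCC1=C[C@@](OC)([C@@H](C)C(=O)SCC)C(OC)=CC1=O
F6 | step 5 | (2R)-2-[(1R)-3-allyl-1,6-dimethoxy-4-oxocyclohexa-2,5-dien-1-yl]propanal | C=CCC1=C[C@@](OC)([C@@H](C)C=O)C(OC)=CC1=O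
F7 | step 7 | N-tosylhydrazone of F6 | C=CCC1=C[C@@](OC)([C@@H](C)/C=N/NS(=O)(=O)c2ccc(C)cc2)C(OC)=CC1=O
A1 | alternative 1 | 2-allyl-4-[(2S)-1-(3,4-dimethoxyphenyl)propan-2-yl]-5-methoxyphenol | C=CCc1cc([C@@H](C)Cc2ccc(OC)c(OC)c2)c(OC)cc1O
A2 | alternative 2 | 2-allyl-5-methoxy-1,4-benzoquinone | C=CCC1=CC(=O)C(OC)=CC1=O
A3 | alternative 2 | (2S)-1-(3,4-dimethoxyphenyl)propan-2-yllithium | [Li][C@@H](C)Cc1ccc(OC)c(OC)c1
A4 | alternative 2 | 2-allyl-4-[(2S)-1-(3,4-dimethoxyphenyl)propan-2-yl]-4-hydroxy-5-methoxycyclohexa-2,5-dien-1-one with the C4 arrangement of 15 | C=CCC1=C[C@@](O)([C@@H](C)Cc2ccc(OC)c(OC)c2)C(OC)=CC1=O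
A5 | alternative 3 | 2-allyl-4,4,5-trimethoxycyclohexa-2,5-dien-1-one | C=CCC1=CC(OC)(OC)C(OC)=CC1=O
A6 | alternative 3 | (E)-1,2-dimethoxy-4-(prop-1-en-1-yl)benzene ((E)-methylisoeugenol) | C/C=C/c1ccc(OC)c(OC)c1
A7 | alternative 3 | (2R,3S,3aR)-5-allyl-2-(3,4-dimethoxyphenyl)-3a-methoxy-3-methyl-3,3a-dihydro-1-benzofuran-6(2H)-one | C=CCC1=C[C@@]2(OC)[C@@H](C)[C@H](c3ccc(OC)c(OC)c3)OC2=CC1=O
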